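**Plan**
1. Retrosynthetic cuts, in order: the acetal protecting groups; then C6–C(=O), which removes the cinnamoyl arm as an E-Weinreb amide; then O1–C8a and C4–C4a together, which lifts the whole C5 unit (O1, C2 with its two methyls, C3, C4) off the benzene ring.
2. This leaves the aryne C4a≡C8a of a phloroglucinol ring (OMOM at C5 and C7) and the chain ⁻O1–C2Me2–C3H(OTHP)–C4H2Cl, which is an O-nucleophile and a C-electrophile in 1,4-relation.
3. Enabling feature: the oxygen on C5 is the neighbour of C4a. In the aryne it sends the alkoxide to the remote C8a and holds the carbanion on C4a, at six-ring distance from C4. The usual questions of a phenol/prenyl-epoxide closure (which flanking OH, five- or six-membered ring) therefore do not arise.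
4. Forward order: the benzene ring is bought; the dihydropyran ring is made by aryne annulation (step 6); the chalcone arm is joined at C6 by directed lithiation and Weinreb acylation (step 9); one acidic deprotection follows (step 10).
5. Stereochemistry: C3 is the stereocentre of methyl (R)-glycidate, and no bond at it is ever broken. The E-alkene comes from a Horner–Wadsworth–Emmons reaction.

Key step: step 6

Remark: atom numbers are those of the chroman (O1, C2, C3, C4, C4a, C5–C8, C8a). The THP acetal carbon is carried as an inconsequential mixture of epimers, is left undefined in the SMILES, and is lost in step 10.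

**Step 1**
Reactants: 1 5-bromoresorcinol
Product: 2 bromoarene bis-MOM ether (1-bromo-3,5-bis(methoxymethoxy)benzene)
Conditions: MOMCl, i-Pr2NEt, CH2Cl2, 0 °C → rt
Reagents that add atoms: chloromethyl methyl ether (MOMCl), COCCl
Why: Williamson-type O-alkylation of both phenols with the reactive α-chloro ether should give acetals that survive all later bases and serve as directing groups in steps 6 and 9.

**Step 2**
Reactants: 2 bromoarene bis-MOM ether
Product: 3 bromo-iodoarene (1-bromo-2-iodo-3,5-bis(methoxymethoxy)benzene)
Conditions: NIS, MeCN, rt, dark
Reagents that add atoms: N-iodosuccinimide, O=C1CCC(=O)N1I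
Why: Electrophilic aromatic iodination should take C2, para to one acetal oxygen and ortho to the other, rather than the more crowded C4 between the two OMOM groups, and the neutral medium spares the acetals.

**Step 3**
Reactants: 4 methyl (R)-glycidate
Product: 5 epoxy alcohol 2-[(2R)-oxiran-2-yl]propan-2-ol
Conditions: MeMgCl (2.2 equiv), THF, −78 → −20 °C; aq NH4Cl
Reagents that add atoms: methylmagnesium chloride, C[Mg]Cl
Why: Double Grignard addition to the ester is faster in the cold than opening of the oxirane, the chiral-pool stereocentre is not enolised, and any opening by magnesium chloride only anticipates step 4.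

**Step 4**
Reactants: 5 epoxy alcohol
Product: 6 chlorodiol (2S)-1-chloro-3-methylbutane-2,3-diol
Conditions: LiCl, AcOH, THF, rt
Reagents that add atoms: lithium chloride, [Li+].[Cl-]
Why: Halohydrin formation by SN2 opening of the terminal epoxide under buffered acid occurs at the unhindered CH2, so the C–O bond at the stereocentre is kept (the descriptor changes only because CH2Cl outranks CMe2OH).

**Step 5**
Reactants: 6 chlorodiol
Product: 7 THP ether (3S)-4-chloro-2-methyl-3-(oxan-2-yloxy)butan-2-ol
Conditions: 3,4-dihydro-2H-pyran (1.05 equiv), PPTS (cat.), CH2Cl2, 0 °C → rt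
Reagents that add atoms: 3,4-dihydro-2H-pyran, C1=COCCC1
Why: Tetrahydropyranylation is much faster at the secondary than at the tertiary hydroxyl, and unlike a silyl or acyl group an acetal cannot migrate to the neighbouring alkoxide of step 6.

**Step 6**
Reactants: 3 bromo-iodoarene; 7 THP ether
Product: 12 protected chromanol (3R)-5,7-bis(methoxymethoxy)-2,2-dimethyl-3-(oxan-2-yloxy)chromane, via potassium alkoxide 8 (not isolated), via bromoaryllithium 9 (not isolated), via aryne 10 (not isolated), via lithiated aryl ether 11 (not isolated)
Conditions: 7, KH, THF, 0 °C; then 3, −78 °C; PhLi (1.1 equiv, slow addition), −78 °C → rt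
Reagents that add atoms: none
Why: Proposed new method: iodine–lithium exchange turns 3 into 9, which loses LiBr to give the aryne 10 (C4a≡C8a); the tertiary alkoxide 8 adds through oxygen to C8a, and the aryl carbanion thus placed on C4a (11) displaces the primary chloride at C4, so that O1–C8a and C4–C4a arise in one flask without any proton source. Both halves are known by themselves, the addition of potassium tert-alkoxides to arynes and the Parham cyclialkylation of o-lithioaryl 3-haloalkyl ethers to chromans, and the closest one-pot type is the aryne annulation in which the aryl anion is caught by a tethered carbonyl group (xanthones from salicylates); the capture by an sp3 C–Cl bond is what is new. The dihydropyran ring closes in the 6-exo-tet mode, favoured by the gem-dimethyl group at C2. No stereocentre is created: C3 is brought in by 7 and stays intact, since substitution occurs at the neighbouring CH2 and C3 carries no acidic hydrogen. Regioselectivity of the addition is secured by the OMOM group on C5, whose inductive pull and the resulting distortion of the aryne send the nucleophile to the remote C8a and leave the charge on C4a beside it, while the OMOM group on C7 is too far away to interfere. Chemoselectivity is secured by the poor leaving group chloride (no 4-exo oxetane closure of 8 in the cold), by the THP acetal (no epoxide, no Payne-type migration, no five-membered ring through the C3 oxygen), by PhLi (its by-product iodobenzene cannot alkylate 11) and by its slow addition, which keeps carbanions scarce so that 8 meets the aryne.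

**Step 7**
Reactants: 13 4-hydroxybenzaldehyde
Product: 14 MOM aldehyde (4-(methoxymethoxy)benzaldehyde)
Conditions: MOMCl, i-Pr2NEt, CH2Cl2, 0 °C → rt
Reagents that add atoms: chloromethyl methyl ether (MOMCl), COCCl
Why: Williamson-type O-alkylation masks the acidic phenol so that the fragment tolerates the aryllithium of step 9 and is released by the same acid as the other acetals.

**Step 8**
Reactants: 14 MOM aldehyde; 15 diethyl [2-(methoxy(methyl)amino)-2-oxoethyl]phosphonate
Product: 16 cinnamoyl Weinreb amide (E)-N-methoxy-3-[4-(methoxymethoxy)phenyl]-N-methylprop-2-enamide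
Conditions: NaH, THF, 0 °C → rt
Reagents that add atoms: none
Why: The Horner–Wadsworth–Emmons reaction of a stabilised phosphonate with an aromatic aldehyde should give the E-alkene under thermodynamic control.

**Step 9**
Reactants: 12 protected chromanol; 16 cinnamoyl Weinreb amide
Product: 18 protected chalcone (E)-1-[(3R)-5,7-bis(methoxymethoxy)-2,2-dimethyl-3-(oxan-2-yloxy)chroman-6-yl]-3-[4-(methoxymethoxy)phenyl]prop-2-en-1-one, via C6-aryllithium 17 (not isolated)
Conditions: n-BuLi, THF, 0 °C; then 16, −78 → 0 °C; aq NH4Cl
Reagents that add atoms: none
Why: Directed ortho-metalation should take C6–H, the only position flanked by two chelating OMOM groups (C8 has one OMOM and the hindered ring oxygen), and the Weinreb ketone synthesis stops at the chelated tetrahedral adduct, so the E-enone appears only on work-up and suffers neither a second nor a conjugate addition.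

**Step 10**
Reactants: 18 protected chalcone
Product: 19 target (E)-1-[(3R)-3,5,7-trihydroxy-2,2-dimethylchroman-6-yl]-3-(4-hydroxyphenyl)prop-2-en-1-one
Conditions: 3 M aq HCl, MeOH, rt → 40 °C
Reagents that add atoms: none
Why: Acid-catalysed acetal exchange with methanol removes the three phenolic MOM groups and the still more labile THP group at once, as is known for MOM-protected 2',4',6'-trioxygenated chalcones, while the low pH avoids the phenoxide that triggers oxa-Michael closure and leaves C3 and the tertiary aryl ether untouched.

**Compound list**
1 | 5-bromobenzene-1,3-diol (5-bromoresorcinol) | Oc1cc(O)cc(Br)c1 | starting material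
2 | 1-bromo-3,5-bis(methoxymethoxy)benzene | COCOc1cc(Br)cc(OCOC)c1 | intermediate
3 | 1-bromo-2-iodo-3,5-bis(methoxymethoxy)benzene | COCOc1cc(Br)c(I)c(OCOC)c1 | intermediate
4 | methyl (2R)-oxirane-2-carboxylate (methyl (R)-glycidate) | COC(=O)[C@H]1CO1 | starting material
5 | 2-[(2R)-oxiran-2-yl]propan-2-ol | CC(C)(O)[C@H]1CO1 | intermediate
6 | (2S)-1-chloro-3-methylbutane-2,3-diol | CC(C)(O)[C@@H](CCl)O | intermediate
7 | (3S)-4-chloro-2-methyl-3-(oxan-2-yloxy)butan-2-ol | CC(C)(O)[C@@H](CCl)OC1CCCCO1 | intermediate
8 | potassium alkoxide of 7 | CC(C)([O-])[C@@H](CCl)OC1CCCCO1.[K+] | intermediate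
9 | [2-bromo-4,6-bis(methoxymethoxy)phenyl]lithium | [Li]c1c(Br)cc(OCOC)cc1OCOC | intermediate
10 | 3,5-bis(methoxymethoxy)benzyne | COCOC1=CC#CC(OCOC)=C1 | intermediate
11 | 2-lithio-3,5-bis(methoxymethoxy)phenyl ether of 7 | [Li]c1c(OCOC)cc(OCOC)cc1OC(C)(C)[C@@H](CCl)OC1CCCCO1 | intermediate
12 | (3R)-5,7-bis(methoxymethoxy)-2,2-dimethyl-3-(oxan-2-yloxy)chromane | CC1(C)Oc2cc(OCOC)cc(OCOC)c2C[C@H]1OC1CCCCO1 | intermediate
13 | 4-hydroxybenzaldehyde | O=Cc1ccc(O)cc1 | starting material
14 | 4-(methoxymethoxy)benzaldehyde | COCOc1ccc(C=O)cc1 | intermediate
15 | diethyl [2-(methoxy(methyl)amino)-2-oxoethyl]phosphonate | CCOP(=O)(CC(=O)N(C)OC)OCC | starting material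
16 | (E)-N-methoxy-3-[4-(methoxymethoxy)phenyl]-N-methylprop-2-enamide | CON(C)C(=O)/C=C/c1ccc(OCOC)cc1 | intermediate
17 | 6-lithio derivative of 12 | CC1(C)Oc2cc(OCOC)c([Li])c(OCOC)c2C[C@H]1OC1CCCCO1 | intermediate
18 | protected chalcone | CC1(C)Oc2cc(OCOC)c(C(=O)/C=C/c3ccc(OCOC)cc3)c(OCOC)c2C[C@H]1OC1CCCCO1 | intermediate
19 | (E)-1-[(3R)-3,5,7-trihydroxy-2,2-dimethylchroman-6-yl]-3-(4-hydroxyphenyl)prop-2-en-1-one | CC1(C)Oc2cc(O)c(C(=O)/C=C/c3ccc(O)cc3)c(O)c2C[C@H]1O | target

**Step count**
Total steps: 10. Longest linear sequence: 6 (steps 3, 4, 5, 6, 9, 10).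

**Steps most likely to fail**

**1. Step 6.**
- What may go wrong:
  - The hindered, aggregated alkoxide may be outrun at the aryne by carbanions (the bromoaryllithium or PhLi).
  - The aryl carbanion may be lost by proton transfer, or parked by iodine transfer from unreacted 3, before the ring closes.
  - The excess alkoxide may alkylate itself on warming.
- Fallback: known chemistry that makes the same two bonds in separate operations. It sets out from 3 and 5 and comes back at 12.
  - Iodine–magnesium exchange on 3 (i-PrMgCl·LiCl, THF, −40 °C, where the o-bromoaryl Grignard reagent does not yet eliminate) is followed by CuI-catalysed opening of epoxide 5 at its terminal carbon, with 5 taken as its magnesium alkoxide. This should give the diol (2R)-1-[2-bromo-4,6-bis(methoxymethoxy)phenyl]-3-methylbutane-2,3-diol F1.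
  - Selective tetrahydropyranylation of the secondary hydroxyl (DHP, PPTS) gives the tertiary alcohol (3R)-4-[2-bromo-4,6-bis(methoxymethoxy)phenyl]-2-methyl-3-(oxan-2-yloxy)butan-2-ol F2.
  - Buchwald–Hartwig-type intramolecular C–O coupling of the tertiary alcohol with the aryl bromide (Pd(OAc)2, bulky di-tert-butyl biaryl phosphine, Cs2CO3, toluene, 90 °C) closes O1–C8a and gives 12.

**2. Step 9.**
- What may go wrong: the doubly ortho-substituted aryllithium may add only sluggishly to the amide, so that proton transfer or conjugate addition takes over, and lithiation may be incomplete.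
- Fallback: it sets out from 12 (through 17) and 16 and comes back at 18.
  - Amide 16 is reduced with DIBAL-H (THF, −78 °C) to the more electrophilic (E)-3-[4-(methoxymethoxy)phenyl]prop-2-enal F3.
  - 1,2-Addition of 17 to this enal gives the allylic benzylic carbinol F4 as a mixture of carbinol epimers.
  - Oxidation with MnO2 (CH2Cl2, rt) erases the new centre and gives 18.

**3. Step 10.**
- What may go wrong: a freed ortho-hydroxyl may close onto the enone by oxa-Michael addition during or after acetal cleavage, or the B-ring MOM group may be cleaved incompletely if the conditions are kept too mild.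
- Fallback: it sets out from 18 and comes back at 19.
  - The deprotection is driven to completion without regard to ring closure (HCl, MeOH, reflux). This should funnel the material into the linear flavanone closed through the C7 oxygen F5 and the angular flavanone closed through the C5 oxygen F6.
  - Both are then reopened by E1cB retro-oxa-Michael reaction in concentrated aqueous KOH at rt, where the chalcone polyphenolate is the favoured form.
  - Rapid acidification at 0 °C with immediate extraction gives 19. C3 is not involved at any point.

**Further compounds**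
F1 | step 6 | (2R)-1-[2-bromo-4,6-bis(methoxymethoxy)phenyl]-3-methylbutane-2,3-diol | CC(C)(O)[C@@H](Cc1c(Br)cc(OCOC)cc1OCOC)O
F2 | step 6 | (3R)-4-[2-bromo-4,6-bis(methoxymethoxy)phenyl]-2-methyl-3-(oxan-2-yloxy)butan-2-ol | CC(C)(O)[C@@H](Cc1c(Br)cc(OCOC)cc1OCOC)OC1CCCCO1
F3 | step 9 | (E)-3-[4-(methoxymethoxy)phenyl]prop-2-enal | O=C/C=C/c1ccc(OCOC)cc1
F4 | step 9 | (E)-1-[(3R)-5,7-bis(methoxymethoxy)-2,2-dimethyl-3-(oxan-2-yloxy)chroman-6-yl]-3-[4-(methoxymethoxy)phenyl]prop-2-en-1-ol (carbinol epimers) | CC1(C)Oc2cc(OCOC)c(C(O)/C=C/c3ccc(OCOC)cc3)c(OCOC)c2C[C@H]1OC1CCCCO1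
F5 | step 10 | linear flavanone closed through the C7 oxygen (epimers at the new aryl-bearing carbon) | CC1(C)Oc2cc3OC(c4ccc(O)cc4)CC(=O)c3c(O)c2C[C@H]1O
F6 | step 10 | angular flavanone closed through the C5 oxygen (epimers at the new aryl-bearing carbon) | CC1(C)Oc2cc(O)c3C(=O)CC(c4ccc(O)cc4)Oc3c2C[C@H]1O
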